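The runs are simulated for an exercise; scatter was added.

The flask is to be reckoned through one ratio instead of a curve fitted to every reading.

| flask | starting material | second substrate | free catalyst | remark | time |
|---|---|---|---|---|---|
| Friday's | 10 mM | 5 mM | 100 µM | run made earlier |  |
| Thursday's | 10 mM | 20 mM | 100 µM | run made earlier |  |
| Monday's | 5 mM | 10 mM | 100 µM | run made earlier |  |
| flask | 10 mM | 10.0 mM | 100 µM |  | 15 d |

| run | time / d | target / % | starting material / % |
|---|---|---|---|
| Friday's | 0.250 | 27.8 | 69.7 |
| Friday's | 0.625 | 52.7 | 38.8 |
| Friday's | 1.67 | 55.4 | 6.3 |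
| Friday's | 4.00 | 19.2 | 0.2 |
| Friday's | 10.0 | 0.9 | 0 |
| Thursday's | 0.250 | 27.4 | 71.0 |
| Thursday's | 0.625 | 50.9 | 39.7 |
| Thursday's | 1.67 | 55.8 | 7.3 |
| Thursday's | 4.00 | 19.6 | 0.2 |
| Thursday's | 10.0 | 0.9 | 0.4 |
| Monday's | 0.250 | 30.7 | 67.4 |
| Monday's | 0.625 | 54.3 | 36.0 |
| Monday's | 1.67 | 54.2 | 5.9 |
| Monday's | 4.00 | 18.5 | 0.1 |
| Monday's | 10.0 | 0.5 | 0.1 |

(scatter of a reading: 0.3 percentage points)

- the analysis behind the earlier runs scatters by 0.3 percentage points, standard deviation

- when, up to 15 d, the flask holds most target
- the amount of target, in percent of the starting material charged, at that time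

Friday's and Thursday's runs, with 5 mM and 20 mM of second substrate, read 55.4% and 55.8% of target at 1.67 d, so the flask, lying between them, is reckoned from Friday's readings. There starting material falls at 1.66 d⁻¹ and late target at 0.510 d⁻¹. Their ratio, s = 0.308, the pace of target's loss over the pace of starting material's loss, is a selectivity factor. For two first-order steps in a row, the highest target is s^(s/(1−s)) of the charge.

From below, the bracket starts at Thursday's reading, 55.8%, an estimate that holds as far as the flask follows that run. From above, target's fall in Friday's run from 1.67 d to 4.00 d gives 0.455 d⁻¹, slower than the late fall, and that stretch opens with 6.3% of starting material still present. That lower pace gives s = 0.275 and an estimated ceiling of 61.3%. The late pace tightens the estimate to 59.2% at 1.03 d.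

The forecast, reasoning that “The maximum occurs where formation equals loss”, gives 58.5% at 1.1 d, inside the bracket and a little below the reckoned peak.

The flask gives 60.8% at 1.13 d, inside the bracket, and the forecast stands within its margins on both.

    starting material + free catalyst ⇌ catalyst intermediate A (K = 50.0 M⁻¹, k = 0.571 M⁻¹ s⁻¹)
    catalyst intermediate A → free catalyst + target (k = 0.00675 s⁻¹)
    second substrate + free catalyst ⇌ catalyst intermediate B (K = 6600 M⁻¹, k = 0.200 M⁻¹ s⁻¹)
    catalyst intermediate B → free catalyst + second product (k = 0.0479 s⁻¹)
    free catalyst + target → free catalyst + over-reaction product (k = 0.0597 M⁻¹ s⁻¹)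

Without the over-reaction step the flask's peak stands at 100% instead of 60.8%. Free catalyst multiplies both the making of target and its over-reaction, so it cancels from s. From the constants s is 0.281, and the same rule gives 60.9% for the flask. That ratio holds no charge of starting material, so the reading s = 0.308 is carried unchanged to the neighbour charged with 4.0 mM of starting material, which peaks at 60.8%.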